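**Retrosynthetic overview**

1. The strategy rests on the pyranone ring (O1, C2, C3, C4, C4a, C8a) fused to a benzene ring whose three adjacent oxygens (O1, 8-OMe, 7-O-allyl) are those of symmetric 2-methoxyresorcinol; C4a is then the only free carbon ortho to O1 and lies para to O7.
2. The C4–C4a bond is cut last: the coumarin comes from aryl propiolate 18 by hydroarylation with monovalent gold. Ester 18 comes from propiolic acid and phenol 16, and 16 from 2-methoxyresorcinol and allylic alcohol 14 by Mitsunobu mono-etherification.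
3. The 2E-alkene of 14 comes from terminal alkyne 11 by methylalumination and formaldehyde trapping. The 5S,6S-diol comes unchanged from 2,3-O-isopropylidene-L-threitol (L-tartrate pool): one CH2OH becomes CH2–C≡CH, the other becomes C(CH3)=CH2.
4. Ring order: the benzene ring is bought, the pyranone ring is closed in step 13, and the two triethylsilyl ethers are removed in step 14.

Key step: step 13

Remark on the chemistry: acetonide diol 1 is taken as purchased (it is the ketalisation/reduction product of diethyl L-tartrate). The acetonide is exchanged for two triethylsilyl ethers before the organoaluminium step, because Me3Al can open isopropylidene acetals and because fluoride deprotection at the end spares the allylic aryl ether.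

**Step 1**
Reactants: 1 (4S,5S)-2,2-dimethyl-1,3-dioxolane-4,5-dimethanol (2,3-O-isopropylidene-L-threitol)
Product: 2 [(4S,5S)-5-({[tert-butyl(dimethyl)silyl]oxy}methyl)-2,2-dimethyl-1,3-dioxolan-4-yl]methanol
Conditions: NaH (1.0 equiv), THF, 0 °C → rt; then TBSCl (1.0 equiv), rt
Reagents that add atoms: tert-butyldimethylsilyl chloride, CC(C)(C)[Si](C)(C)Cl
Why: O-silylation of the monosodium alkoxide of a C2-symmetric diol should stop at the mono-ether because the two hydroxyls are equivalent and only one alkoxide is formed; no stereocentre is touched.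

**Step 2**
Reactants: 2 mono-TBS ether
Product: 3 [(4S,5S)-5-({[tert-butyl(dimethyl)silyl]oxy}methyl)-2,2-dimethyl-1,3-dioxolan-4-yl]methyl trifluoromethanesulfonate
Conditions: Tf2O, pyridine, CH2Cl2, −78 → −20 °C; cold aqueous wash, used crude at once
Reagents that add atoms: trifluoromethanesulfonic anhydride, O=S(=O)(OS(=O)(=O)C(F)(F)F)C(F)(F)F
Why: O-sulfonylation of the primary alcohol gives a primary triflate, the leaving group needed for clean substitution beside a β-oxygen; silyl ether and acetonide are inert at low temperature.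

**Step 3**
Reactants: 3 primary triflate
Product: 4 tert-butyl(dimethyl)({(4S,5S)-2,2-dimethyl-5-[3-(trimethylsilyl)prop-2-yn-1-yl]-1,3-dioxolan-4-yl}methoxy)silane
Conditions: Me3SiC≡CH, n-BuLi, THF, −78 °C; then 3, DMPU, −78 → −20 °C
Reagents that add atoms: (trimethylsilyl)acetylene (used as its lithium salt), C#C[Si](C)(C)C
Why: SN2 alkynylation of a primary alkyl triflate by a lithium acetylide forms the C3–C4 bond at a CH2 carbon, so the neighbouring stereocentre is not involved.

**Step 4**
Reactants: 4 silylated alkyne
Product: 5 [(4S,5S)-2,2-dimethyl-5-(prop-2-yn-1-yl)-1,3-dioxolan-4-yl]methanol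
Conditions: Bu4NF (2.5 equiv), THF, 0 °C → rt
Reagents that add atoms: none
Why: Fluoride desilylation cleaves the primary O–Si bond and the C(sp)–Si bond in one operation and leaves the acetonide untouched.

**Step 5**
Reactants: 5 primary alcohol
Product: 7 1-[(4S,5S)-2,2-dimethyl-5-(prop-2-yn-1-yl)-1,3-dioxolan-4-yl]ethan-1-ol (mixture of carbinol epimers), via aldehyde 6 (not isolated)
Conditions: (COCl)2, DMSO, THF, −78 °C; Et3N, −78 → 0 °C; then MeMgBr (excess), −78 → 0 °C
Reagents that add atoms: methylmagnesium bromide, C[Mg]Br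
Why: Swern oxidation followed by Grignard addition in the same flask avoids isolating the hydrate-prone α-alkoxy aldehyde; the new carbinol centre forms as a mixture, which is of no consequence because the next step oxidises it.

**Step 6**
Reactants: 7 secondary alcohol
Product: 8 1-[(4R,5S)-2,2-dimethyl-5-(prop-2-yn-1-yl)-1,3-dioxolan-4-yl]ethan-1-one
Conditions: Dess–Martin periodinane, CH2Cl2, rt
Reagents that add atoms: none
Why: Dess–Martin oxidation of the secondary alcohol gives the methyl ketone under near-neutral conditions, and the α-centre is safe because the trans-dioxolane is the thermodynamically preferred arrangement (the change of descriptor to 4R is a priority change only).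

**Step 7**
Reactants: 8 methyl ketone
Product: 9 (4S,5S)-2,2-dimethyl-4-(prop-1-en-2-yl)-5-(prop-2-yn-1-yl)-1,3-dioxolane
Conditions: Ph3PCH3Br, KOtBu, THF, 0 °C → rt
Reagents that add atoms: methyltriphenylphosphonium bromide, C[P+](c1ccccc1)(c1ccccc1)c1ccccc1.[Br-]
Why: Wittig methylenation converts the acetyl group into the isopropenyl group; the non-stabilised ylide is too weak a base to deprotonate the terminal alkyne to any extent, and the trans-acetonide holds the α-centre.

**Step 8**
Reactants: 9 isopropenyl acetonide
Product: 10 (4S,5S)-6-methylhept-6-en-1-yne-4,5-diol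
Conditions: AcOH/H2O 4:1, 50 °C; evaporation with toluene
Reagents that add atoms: none
Why: Acid-catalysed acetal hydrolysis breaks only the bonds to the acetal carbon, so both carbinol configurations are retained.

**Step 9**
Reactants: 10 diol
Product: 11 (4S,5S)-6-methyl-4,5-bis[(triethylsilyl)oxy]hept-6-en-1-yne
Conditions: Et3SiCl (2.5 equiv), imidazole, DMF, 0 °C → rt
Reagents that add atoms: chlorotriethylsilane, CC[Si](Cl)(CC)CC
Why: Imidazole-promoted O-silylation of both secondary hydroxyls gives ethers that tolerate organoaluminium reagents and are removed by fluoride at the end.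

**Step 10**
Reactants: 11 terminal alkyne
Product: 14 (2E,5S,6S)-3,7-dimethyl-5,6-bis[(triethylsilyl)oxy]octa-2,7-dien-1-ol, via alkenyldimethylalane 12 (not isolated), via lithium alkenylaluminate 13 (not isolated)
Conditions: Me3Al (3 equiv), Cp2ZrCl2 (0.3 equiv), CH2Cl2, 0 °C → rt; then n-BuLi, −78 → 0 °C; then (CH2O)n, THF, rt; Rochelle salt work-up
Reagents that add atoms: trimethylaluminium, C[Al](C)C; paraformaldehyde (formaldehyde), C=O
Why: Negishi zirconium-catalysed syn-carboalumination puts methyl on the internal and aluminium on the terminal alkyne carbon on the same face, and the aluminate attacks formaldehyde with retention, which fixes the 2E geometry; the 1,1-disubstituted alkene is not carbometalated under these conditions.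

**Step 11**
Reactants: 14 allylic alcohol; 15 2-methoxyresorcinol (2-methoxybenzene-1,3-diol, 3 equiv)
Product: 16 2-methoxy-3-{[(2E,5S,6S)-3,7-dimethyl-5,6-bis(triethylsilyloxy)octa-2,7-dien-1-yl]oxy}phenol
Conditions: PPh3, DIAD, THF, 0 °C → rt
Reagents that add atoms: none
Why: Mitsunobu etherification of a primary allylic alcohol by a phenol proceeds by SN2 at C1 with the alkene geometry kept, and the excess of the symmetric diphenol, whose two hydroxyls are equivalent, should hold the reaction at the mono-ether.

**Step 12**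
Reactants: 16 phenol; 17 propiolic acid
Product: 18 2-methoxy-3-{[(2E,5S,6S)-3,7-dimethyl-5,6-bis(triethylsilyloxy)octa-2,7-dien-1-yl]oxy}phenyl prop-2-ynoate
Conditions: DCC, DMAP (5 mol %), CH2Cl2, −20 → 0 °C
Reagents that add atoms: none
Why: Steglich carbodiimide esterification acylates the remaining phenol at low temperature, where conjugate addition to the propiolate is slow.

**Step 13**
Reactants: 18 aryl propiolate
Product: 19 7-{[(2E,5S,6S)-3,7-dimethyl-5,6-bis(triethylsilyloxy)octa-2,7-dien-1-yl]oxy}-8-methoxy-2H-chromen-2-one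
Conditions: [(2-biphenylyl)(t-Bu)2P]Au(NCMe)SbF6 (5 mol %), CH2Cl2, rt
Reagents that add atoms: none
Why: The cationic monovalent gold centre binds the terminal alkyne, the arene carbon ortho to the ester oxygen (the future C4a) attacks the terminal alkyne carbon anti to gold in a Friedel–Crafts manner, and rearomatisation followed by protodeauration releases the coumarin and the catalyst. The closest known reaction type is the gold- or palladium-catalysed intramolecular hydroarylation of aryl alkynoates, which is established for oxygenated aryl propiolates at room temperature. The pyranone ring is closed in the 6-endo-dig mode by forming C4–C4a; no stereocentre is formed, and the 5S,6S centres and the 2E alkene lie far from the reacting site. Regioselectivity is secured by the substrate: of the two carbons ortho to the ester oxygen one carries the methoxy group, so only one ring fusion is possible, and the attacking carbon is para to the allyloxy oxygen and thus the most nucleophilic free position. Chemoselectivity for the alkyne over the two side-chain alkenes follows from the alkynophilicity of gold and from the fact that either alkene could reach the alkyne only through a ring of ten or more atoms. The silver-free, near-neutral catalyst should leave the triethylsilyl ethers and the allylic aryl ether intact.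

**Step 14**
Reactants: 19 bis-silylated coumarin
Product: 20 7-{[(2E,5S,6S)-5,6-dihydroxy-3,7-dimethylocta-2,7-dien-1-yl]oxy}-8-methoxy-2H-chromen-2-one (CNP0214345.1)
Conditions: HF·pyridine, pyridine, THF, 0 °C → rt
Reagents that add atoms: none
Why: Buffered fluoride desilylation cleaves both Si–O bonds without acid strong enough to ionise the allylic aryl ether or base strong enough to open the lactone, so the diol is released with both configurations unchanged.

**Compound list**

1 | (4S,5S)-2,2-dimethyl-1,3-dioxolane-4,5-dimethanol | OC[C@@H]1OC(C)(C)O[C@H]1CO | starting material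
2 | [(4S,5S)-5-({[tert-butyl(dimethyl)silyl]oxy}methyl)-2,2-dimethyl-1,3-dioxolan-4-yl]methanol | CC(C)(C)[Si](C)(C)OC[C@@H]1OC(C)(C)O[C@H]1CO | intermediate
3 | [(4S,5S)-5-({[tert-butyl(dimethyl)silyl]oxy}methyl)-2,2-dimethyl-1,3-dioxolan-4-yl]methyl trifluoromethanesulfonate | CC(C)(C)[Si](C)(C)OC[C@@H]1OC(C)(C)O[C@H]1COS(=O)(=O)C(F)(F)F | intermediate
4 | tert-butyl(dimethyl)({(4S,5S)-2,2-dimethyl-5-[3-(trimethylsilyl)prop-2-yn-1-yl]-1,3-dioxolan-4-yl}methoxy)silane | CC(C)(C)[Si](C)(C)OC[C@@H]1OC(C)(C)O[C@H]1CC#C[Si](C)(C)C | intermediate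
5 | [(4S,5S)-2,2-dimethyl-5-(prop-2-yn-1-yl)-1,3-dioxolan-4-yl]methanol | OC[C@@H]1OC(C)(C)O[C@H]1CC#C | intermediate
6 | (4R,5S)-2,2-dimethyl-5-(prop-2-yn-1-yl)-1,3-dioxolane-4-carbaldehyde | O=C[C@@H]1OC(C)(C)O[C@H]1CC#C | intermediate
7 | 1-[(4S,5S)-2,2-dimethyl-5-(prop-2-yn-1-yl)-1,3-dioxolan-4-yl]ethan-1-ol (carbinol epimers) | CC(O)[C@@H]1OC(C)(C)O[C@H]1CC#C | intermediate
8 | 1-[(4R,5S)-2,2-dimethyl-5-(prop-2-yn-1-yl)-1,3-dioxolan-4-yl]ethan-1-one | CC(=O)[C@@H]1OC(C)(C)O[C@H]1CC#C | intermediate
9 | (4S,5S)-2,2-dimethyl-4-(prop-1-en-2-yl)-5-(prop-2-yn-1-yl)-1,3-dioxolane | C=C(C)[C@@H]1OC(C)(C)O[C@H]1CC#C | intermediate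
10 | (4S,5S)-6-methylhept-6-en-1-yne-4,5-diol | C=C(C)[C@H](O)[C@@H](O)CC#C | intermediate
11 | (4S,5S)-6-methyl-4,5-bis[(triethylsilyl)oxy]hept-6-en-1-yne | C=C(C)[C@H](O[Si](CC)(CC)CC)[C@@H](O[Si](CC)(CC)CC)CC#C | intermediate
12 | [(1E,4S,5S)-2,6-dimethyl-4,5-bis(triethylsilyloxy)hepta-1,6-dien-1-yl]dimethylalumane | C=C(C)[C@H](O[Si](CC)(CC)CC)[C@@H](O[Si](CC)(CC)CC)C/C(C)=C/[Al](C)C | intermediate
13 | lithium butyl[(1E,4S,5S)-2,6-dimethyl-4,5-bis(triethylsilyloxy)hepta-1,6-dien-1-yl]dimethylaluminate | [Li+].C=C(C)[C@H](O[Si](CC)(CC)CC)[C@@H](O[Si](CC)(CC)CC)C/C(C)=C/[Al-](C)(C)CCCC | intermediate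
14 | (2E,5S,6S)-3,7-dimethyl-5,6-bis[(triethylsilyl)oxy]octa-2,7-dien-1-ol | C=C(C)[C@H](O[Si](CC)(CC)CC)[C@@H](O[Si](CC)(CC)CC)C/C(C)=C/CO | intermediate
15 | 2-methoxyresorcinol (2-methoxybenzene-1,3-diol) | COc1c(O)cccc1O | starting material
16 | 2-methoxy-3-{[(2E,5S,6S)-3,7-dimethyl-5,6-bis(triethylsilyloxy)octa-2,7-dien-1-yl]oxy}phenol | C=C(C)[C@H](O[Si](CC)(CC)CC)[C@@H](O[Si](CC)(CC)CC)C/C(C)=C/COc1cccc(O)c1OC | intermediate
17 | propiolic acid (prop-2-ynoic acid) | C#CC(=O)O | starting material
18 | 2-methoxy-3-{[(2E,5S,6S)-3,7-dimethyl-5,6-bis(triethylsilyloxy)octa-2,7-dien-1-yl]oxy}phenyl prop-2-ynoate | C=C(C)[C@H](O[Si](CC)(CC)CC)[C@@H](O[Si](CC)(CC)CC)C/C(C)=C/COc1cccc(OC(=O)C#C)c1OC | intermediate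
19 | 7-{[(2E,5S,6S)-3,7-dimethyl-5,6-bis(triethylsilyloxy)octa-2,7-dien-1-yl]oxy}-8-methoxy-2H-chromen-2-one | C=C(C)[C@H](O[Si](CC)(CC)CC)[C@@H](O[Si](CC)(CC)CC)C/C(C)=C/COc1ccc2ccc(=O)oc2c1OC | intermediate
20 | 7-{[(2E,5S,6S)-5,6-dihydroxy-3,7-dimethylocta-2,7-dien-1-yl]oxy}-8-methoxy-2H-chromen-2-one | C=C(C)[C@H](O)[C@@H](O)C/C(C)=C/COc1ccc2ccc(=O)oc2c1OC | target

**Step count**

Total step count: 14. Longest linear sequence: 14 steps (1 → 20); 15 and 17 enter at steps 11 and 12.

**Steps most likely to fail**

Step 13 (hydroarylation). The catalyst may be consumed or slowed by the terminal propiolate (oligomerisation, gold acetylide formation), and traces of acid formed from the counter-ion may cleave the triethylsilyl ethers or ionise the allylic aryl ether before ring closure is complete. Fallback: from phenol 16, ortho-formylation with MgCl2, Et3N and paraformaldehyde in MeCN at reflux should occur at the single free ortho carbon and give 2-hydroxy-3-methoxy-4-{[(2E,5S,6S)-3,7-dimethyl-5,6-bis(triethylsilyloxy)octa-2,7-dien-1-yl]oxy}benzaldehyde F1. Treating F1 with ketenylidenetriphenylphosphorane (Ph3P=C=C=O) in toluene at 90 °C acylates the phenol and closes the pyranone ring by intramolecular Wittig reaction at C3–C4, which gives 19 and rejoins the route there without passing through 18.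

Step 10 (methylalumination and hydroxymethylation). Carbometalation may stall because the aluminium reagent is tied up by the two silyloxy groups, the aluminate may be protonated instead of trapped by formaldehyde, and the Lewis-acidic medium may strip a triethylsilyl group. Fallback: from alkyne 11, deprotonation with n-BuLi and addition to paraformaldehyde gives (5S,6S)-7-methyl-5,6-bis(triethylsilyloxy)oct-7-en-2-yn-1-ol F2. Alkoxide-directed anti-hydroalumination with NaAlH2(OCH2CH2OMe)2 in THF followed by iodine at −78 °C gives (2Z,5S,6S)-3-iodo-7-methyl-5,6-bis(triethylsilyloxy)octa-2,7-dien-1-ol F3, with iodine cis to CH2OH. Coupling with Me2CuLi in Et2O at 0 °C replaces iodine by methyl with retention and gives the 2E alcohol 14, where the route is rejoined.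

Step 11 (Mitsunobu mono-etherification). The mono-ether may react again to give the bis-ether, betaine protonation by the hindered, weakly acidic diphenol may be slow so that the hydrazide is alkylated instead, and some SN2′ attack may occur. Fallback: from alcohol 14, CBr4 and PPh3 in CH2Cl2 at 0 °C give (2E,5S,6S)-1-bromo-3,7-dimethyl-5,6-bis(triethylsilyloxy)octa-2,7-diene F4 (numbered as in 14). Williamson alkylation of 15 (large excess, removed afterwards by a basic wash) with F4 and K2CO3 in acetone at rt gives phenol 16, where the route is rejoined.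

**Further compounds**

F1 | step 13 | 2-hydroxy-3-methoxy-4-{[(2E,5S,6S)-3,7-dimethyl-5,6-bis(triethylsilyloxy)octa-2,7-dien-1-yl]oxy}benzaldehyde | C=C(C)[C@H](O[Si](CC)(CC)CC)[C@@H](O[Si](CC)(CC)CC)C/C(C)=C/COc1ccc(C=O)c(O)c1OC
F2 | step 10 | (5S,6S)-7-methyl-5,6-bis(triethylsilyloxy)oct-7-en-2-yn-1-ol | C=C(C)[C@H](O[Si](CC)(CC)CC)[C@@H](O[Si](CC)(CC)CC)CC#CCO
F3 | step 10 | (2Z,5S,6S)-3-iodo-7-methyl-5,6-bis(triethylsilyloxy)octa-2,7-dien-1-ol | C=C(C)[C@H](O[Si](CC)(CC)CC)[C@@H](O[Si](CC)(CC)CC)C/C(I)=C/CO
F4 | step 11 | (2E,5S,6S)-1-bromo-3,7-dimethyl-5,6-bis(triethylsilyloxy)octa-2,7-diene | C=C(C)[C@H](O[Si](CC)(CC)CC)[C@@H](O[Si](CC)(CC)CC)C/C(C)=C/CBr
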